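**Plan**

- Numbering: isochromanone numbering is used (C1 lactone carbonyl, O2, C3 hemiketal carbon, C4 methine, C4a–C8a = ring A), C9 is the CH2O carbon, and ring B is the trimethylresorcylate ring.
- Cuts: first O2–C3 (the lactol is opened to a C3 keto acid), then ring A, taken back to a cyclohexane-1,3-dione, at C7–C8 and C4a–C8a, then C4a=C5, C3–C4 and the C9–O ester bond.
- Enabling feature: on ring A the C6 methoxyl and C8 hydroxyl are 1,3-related with C7–H between them, C8a carries the C1 carboxyl and C5 a methyl. Ring A is therefore the dehydro form of a Michael–Claisen adduct of a malonate (C1, C8a, C8) with a 3-methyl-3-en-2-one (C7, C6, C5, C4a).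
- Forward: the ring B acid is made from atraric acid and the chain C9–C3–C4–C4a is grown on its ester oxygen. Ring A is then closed on the chain and aromatized, and the lactol ring forms last, when hydrogenolysis frees the C1 acid.
- Stereochemistry: C4 (S) is set by a Brown (E)-crotylboration and carried through unchanged. The carbinol centre made with it is later oxidized to the C3 ketone, and the hemiketal centre C3 (R) is set by equilibration.

Key step: step 11

Assumption: the 3R configuration of the hemiketal carbon is taken to be the epimer favoured when the lactol equilibrates through the open keto acid (axial hydroxyl, trans to a pseudo-axial C4 methyl), so no reagent is used to set it.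

**Route**

Step 1
Reactants: 1 atraric acid (methyl 2,4-dihydroxy-3,6-dimethylbenzoate)
Product: 2 methyl 5-formyl-2,4-dihydroxy-3,6-dimethylbenzoate
Conditions: Cl2CHOCH3, TiCl4, CH2Cl2, 0 °C to rt; then ice-cold 1 M HCl
Reagents that add atoms: dichloromethyl methyl ether, COC(Cl)Cl; water, O
Why: Rieche formylation is an electrophilic aromatic substitution that can occur only at C5 of the benzoate, the single unsubstituted ring position, which is activated ortho and para by the two hydroxyls.

Step 2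
Reactants: 2 methyl 5-formyl-2,4-dihydroxy-3,6-dimethylbenzoate
Product: 4 methyl 2,4-dihydroxy-3,5,6-trimethylbenzoate, via benzylic alcohol 3 (not isolated)
Conditions: H2 (3 bar), 10% Pd/C, AcOH, HCl (cat.), rt
Reagents that add atoms: none
Why: Catalytic hydrogenation of the aryl aldehyde gives the ortho-hydroxybenzylic alcohol 3, whose activated benzylic C–O bond should undergo hydrogenolysis under the same acidic conditions to leave the methyl group, the ester being inert.

Step 3
Reactants: 4 methyl 2,4-dihydroxy-3,5,6-trimethylbenzoate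
Product: 5 methyl 2,4-bis(benzyloxy)-3,5,6-trimethylbenzoate
Conditions: BnBr, K2CO3, Bu4NI (cat.), DMF, 60 °C
Reagents that add atoms: benzyl bromide, BrCc1ccccc1
Why: Williamson etherification with carbonate in warm DMF should alkylate both the free and the ester-chelated phenol, and C-alkylation is not an option because every ring carbon is substituted.

Step 4
Reactants: 5 methyl 2,4-bis(benzyloxy)-3,5,6-trimethylbenzoate
Product: 6 2,4-bis(benzyloxy)-3,5,6-trimethylbenzoic acid
Conditions: KOH, DMSO/H2O (4:1), 100 °C; then 1 M HCl, 0 °C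
Reagents that add atoms: potassium hydroxide, [K+].[OH-]
Why: Saponification of this di-ortho-substituted ester needs the poorly solvated hydroxide of aqueous DMSO at 100 °C, conditions to which aryl benzyl ethers are inert, and cold acidification avoids decarboxylation.

Step 5
Reactants: 6 2,4-bis(benzyloxy)-3,5,6-trimethylbenzoic acid
Product: 7 prop-2-en-1-yl 2,4-bis(benzyloxy)-3,5,6-trimethylbenzoate
Conditions: allyl bromide, K2CO3, DMF, rt
Reagents that add atoms: allyl bromide, C=CCBr
Why: SN2 O-alkylation of the carboxylate esterifies the hindered acid without any attack at its shielded carbonyl carbon and brings in C9 and C3.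

Step 6
Reactants: 7 prop-2-en-1-yl 2,4-bis(benzyloxy)-3,5,6-trimethylbenzoate
Product: 9 2-oxoethyl 2,4-bis(benzyloxy)-3,5,6-trimethylbenzoate, via vicinal diol 8 (not isolated)
Conditions: OsO4 (2 mol%), NaIO4, 2,6-lutidine, dioxane/H2O (3:1), rt
Reagents that add atoms: osmium tetroxide, O=[Os](=O)(=O)=O; sodium periodate, [Na+].[O-]I(=O)(=O)=O
Why: Lemieux–Johnson oxidation (dihydroxylation, then periodate cleavage of diol 8) cuts the terminal alkene to the aldehyde without exposing the electron-rich, benzyl-protected arene to ozone.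

Step 7
Reactants: 9 2-oxoethyl 2,4-bis(benzyloxy)-3,5,6-trimethylbenzoate
Product: 11 (2S,3S)-2-hydroxy-3-methylpent-4-en-1-yl 2,4-bis(benzyloxy)-3,5,6-trimethylbenzoate, via diisopinocampheylborinate 10 (not isolated)
Conditions: (E)-but-2-ene, KOtBu, n-BuLi, THF, −78 to −45 °C; (−)-Ipc2BOMe [from (+)-α-pinene], −78 °C; BF3·OEt2; 9, −78 °C; then H2O2, pH 7 buffer, MeOH, 0 °C to rt
Reagents that add atoms: (E)-but-2-ene, C/C=C/C
Why: Brown crotylboration proceeds through a closed chair transition state in which the E geometry of the crotyl group fixes the anti methyl/hydroxyl relationship and the isopinocampheyl groups derived from (+)-α-pinene direct addition to the Si face of the aldehyde, so C4 should be formed as S (carbinol carbon S), the buffered peroxide work-up sparing the ester.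

Step 8
Reactants: 11 (2S,3S)-2-hydroxy-3-methylpent-4-en-1-yl 2,4-bis(benzyloxy)-3,5,6-trimethylbenzoate
Product: 12 (2S,3S)-2-[(tert-butyldimethylsilyl)oxy]-3-methylpent-4-en-1-yl 2,4-bis(benzyloxy)-3,5,6-trimethylbenzoate
Conditions: TBSOTf, 2,6-lutidine, CH2Cl2, −78 to 0 °C
Reagents that add atoms: tert-butyldimethylsilyl triflate, CC(C)(C)[Si](C)(C)OS(=O)(=O)C(F)(F)F
Why: Silylation with the silyl triflate and 2,6-lutidine protects the hindered secondary alcohol at low temperature as a base-stable ether and blocks acyl migration from the C9 oxygen.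

Step 9
Reactants: 12 (2S,3S)-2-[(tert-butyldimethylsilyl)oxy]-3-methylpent-4-en-1-yl 2,4-bis(benzyloxy)-3,5,6-trimethylbenzoate
Product: 14 (2S,3R)-2-[(tert-butyldimethylsilyl)oxy]-3-methyl-4-oxobutyl 2,4-bis(benzyloxy)-3,5,6-trimethylbenzoate, via vicinal diol 13 (not isolated)
Conditions: OsO4 (2 mol%), NaIO4, 2,6-lutidine, dioxane/H2O (3:1), 0 °C to rt
Reagents that add atoms: osmium tetroxide, O=[Os](=O)(=O)=O; sodium periodate, [Na+].[O-]I(=O)(=O)=O
Why: A second Lemieux–Johnson oxidation cleaves the vinyl group under lutidine-buffered, near-neutral conditions that should leave the α-stereocentre of the aldehyde (C4; the descriptor changes to R only through ligand priorities) untouched, and the aldehyde is used at once.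

Step 10
Reactants: 14 (2S,3R)-2-[(tert-butyldimethylsilyl)oxy]-3-methyl-4-oxobutyl 2,4-bis(benzyloxy)-3,5,6-trimethylbenzoate; 15 3-(triphenylphosphoranylidene)butan-2-one
Product: 16 (2S,3S,4E)-2-[(tert-butyldimethylsilyl)oxy]-3,5-dimethyl-6-oxohept-4-en-1-yl 2,4-bis(benzyloxy)-3,5,6-trimethylbenzoate
Conditions: 15 (2 equiv), toluene, 90 °C
Reagents that add atoms: none
Why: Wittig olefination with the stabilized, weakly basic acyl ylide should give the (E)-trisubstituted enone (C4a=C5) without enolizing the α-branched aldehyde.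

Step 11
Reactants: 16 (2S,3S,4E)-2-[(tert-butyldimethylsilyl)oxy]-3,5-dimethyl-6-oxohept-4-en-1-yl 2,4-bis(benzyloxy)-3,5,6-trimethylbenzoate; 17 dibenzyl malonate
Product: 19 benzyl 2-[(2S,3S)-4-{[2,4-bis(benzyloxy)-3,5,6-trimethylbenzoyl]oxy}-3-[(tert-butyldimethylsilyl)oxy]butan-2-yl]-3-methyl-4,6-dioxocyclohexane-1-carboxylate, via Michael adduct 18 (not isolated)
Conditions: 17 (1.5 equiv), NaH (0.2 equiv), THF, 0 °C to rt; then NaH (3 equiv), BnOH (0.1 equiv), 45 °C; then 1 M HCl, 0 °C
Reagents that add atoms: none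
Why: In this Michael–Claisen annulation the sodium enolate of 17 adds to the β-carbon of the enone (C4a–C8a), proton transfer then gives the methyl ketone enolate, and this attacks one benzyl ester with loss of benzyl oxide (C7–C8). The closest known reaction is the malonate/enone route to cyclohexane-1,3-diones used for dimedone and dihydroresorcylates. Ring A closes in a 6-(enolendo)-exo-trig Claisen step, the only productive ring size open to either ketone enolate, and formation of the doubly stabilized dione enolate should pull the reversible Michael step forward. The new ring stereocentres (C4a, C5, C8a) are not controlled and need not be, because step 12 removes them, while C4 is no longer acidic once the conjugate addition has taken place. The selectivity needed is conjugate addition ahead of γ-deprotonation at C4: the malonate is far more acidic than the γ-hydrogen, so with substoichiometric NaH the only base present while enone remains is the malonate anion, and the stronger base is added only afterwards. The ring B ester should survive because its carbonyl is shielded by two ortho substituents.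

Step 12
Reactants: 19 benzyl 2-[(2S,3S)-4-{[2,4-bis(benzyloxy)-3,5,6-trimethylbenzoyl]oxy}-3-[(tert-butyldimethylsilyl)oxy]butan-2-yl]-3-methyl-4,6-dioxocyclohexane-1-carboxylate
Product: 20 benzyl 2-[(2S,3S)-4-{[2,4-bis(benzyloxy)-3,5,6-trimethylbenzoyl]oxy}-3-[(tert-butyldimethylsilyl)oxy]butan-2-yl]-4,6-dihydroxy-3-methylbenzoate
Conditions: DDQ (1.1 equiv), 1,4-dioxane, rt
Reagents that add atoms: none
Why: Quinone dehydrogenation: DDQ should take hydride from C4a of the enolized β-keto ester, as it does with other enolized β-dicarbonyl compounds, and the resulting cyclohexenedione tautomerizes to the resorcylate, which removes C4a, C5 and C8a as stereocentres under neutral conditions that leave the silyl ether, benzyl ethers and esters alone.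

Step 13
Reactants: 20 benzyl 2-[(2S,3S)-4-{[2,4-bis(benzyloxy)-3,5,6-trimethylbenzoyl]oxy}-3-[(tert-butyldimethylsilyl)oxy]butan-2-yl]-4,6-dihydroxy-3-methylbenzoate
Product: 21 benzyl 2-[(2S,3S)-4-{[2,4-bis(benzyloxy)-3,5,6-trimethylbenzoyl]oxy}-3-[(tert-butyldimethylsilyl)oxy]butan-2-yl]-6-hydroxy-4-methoxy-3-methylbenzoate
Conditions: MeI (1.2 equiv), K2CO3, acetone, rt
Reagents that add atoms: iodomethane, CI
Why: Williamson methylation should be selective for the C6 hydroxyl because it is the more acidic, unchelated phenol, whereas the C8 hydroxyl is held in a hydrogen bond to the C1 ester carbonyl.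

Step 14
Reactants: 21 benzyl 2-[(2S,3S)-4-{[2,4-bis(benzyloxy)-3,5,6-trimethylbenzoyl]oxy}-3-[(tert-butyldimethylsilyl)oxy]butan-2-yl]-6-hydroxy-4-methoxy-3-methylbenzoate
Product: 22 benzyl 2-[(2S,3S)-4-{[2,4-bis(benzyloxy)-3,5,6-trimethylbenzoyl]oxy}-3-hydroxybutan-2-yl]-6-hydroxy-4-methoxy-3-methylbenzoate
Conditions: HF·pyridine, pyridine, THF, 0 °C to rt
Reagents that add atoms: none
Why: Desilylation with buffered HF·pyridine frees the carbinol without generating an alkoxide, so that neither closure onto the electron-rich, di-ortho-substituted C1 benzyl ester nor migration of the ring B acyl group is expected.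

Step 15
Reactants: 22 benzyl 2-[(2S,3S)-4-{[2,4-bis(benzyloxy)-3,5,6-trimethylbenzoyl]oxy}-3-hydroxybutan-2-yl]-6-hydroxy-4-methoxy-3-methylbenzoate
Product: 23 benzyl 2-[(2S)-4-{[2,4-bis(benzyloxy)-3,5,6-trimethylbenzoyl]oxy}-3-oxobutan-2-yl]-6-hydroxy-4-methoxy-3-methylbenzoate
Conditions: Dess–Martin periodinane, CH2Cl2, 0 °C to rt; Na2S2O3/pH 7 buffer work-up
Reagents that add atoms: none
Why: Dess–Martin oxidation converts the carbinol into the C3 ketone under neutral conditions, and C4 should keep its configuration because the di-ortho-substituted aryl group cannot become coplanar with an enol.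

Step 16
Reactants: 23 benzyl 2-[(2S)-4-{[2,4-bis(benzyloxy)-3,5,6-trimethylbenzoyl]oxy}-3-oxobutan-2-yl]-6-hydroxy-4-methoxy-3-methylbenzoate
Product: 25 [(3R,4S)-3,8-dihydroxy-6-methoxy-4,5-dimethyl-1-oxo-3,4-dihydro-1H-isochromen-3-yl]methyl 2,4-dihydroxy-3,5,6-trimethylbenzoate, via keto acid 24 (not isolated)
Conditions: H2 (1 bar), 10% Pd/C, EtOAc, rt
Reagents that add atoms: none
Why: Hydrogenolysis removes the benzyl ester and both benzyl ethers, the freed C1 acid adds to the C3 ketone in a six-membered lactol closure, and the hemiketal carbon should settle by equilibration through keto acid 24 as the 3R epimer.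

**Compound list**

1 | atraric acid (methyl 2,4-dihydroxy-3,6-dimethylbenzoate) | COC(=O)c1c(C)cc(O)c(C)c1O | starting material
2 | methyl 5-formyl-2,4-dihydroxy-3,6-dimethylbenzoate | COC(=O)c1c(C)c(C=O)c(O)c(C)c1O | intermediate
3 | methyl 2,4-dihydroxy-5-(hydroxymethyl)-3,6-dimethylbenzoate (not isolated) | COC(=O)c1c(C)c(CO)c(O)c(C)c1O | intermediate
4 | methyl 2,4-dihydroxy-3,5,6-trimethylbenzoate | COC(=O)c1c(C)c(C)c(O)c(C)c1O | intermediate
5 | methyl 2,4-bis(benzyloxy)-3,5,6-trimethylbenzoate | COC(=O)c1c(C)c(C)c(OCc2ccccc2)c(C)c1OCc1ccccc1 | intermediate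
6 | 2,4-bis(benzyloxy)-3,5,6-trimethylbenzoic acid | OC(=O)c1c(C)c(C)c(OCc2ccccc2)c(C)c1OCc1ccccc1 | intermediate
7 | prop-2-en-1-yl 2,4-bis(benzyloxy)-3,5,6-trimethylbenzoate | C=CCOC(=O)c1c(C)c(C)c(OCc2ccccc2)c(C)c1OCc1ccccc1 | intermediate
8 | 2,3-dihydroxypropyl 2,4-bis(benzyloxy)-3,5,6-trimethylbenzoate (racemic, not isolated) | OCC(O)COC(=O)c1c(C)c(C)c(OCc2ccccc2)c(C)c1OCc1ccccc1 | intermediate
9 | 2-oxoethyl 2,4-bis(benzyloxy)-3,5,6-trimethylbenzoate | O=CCOC(=O)c1c(C)c(C)c(OCc2ccccc2)c(C)c1OCc1ccccc1 | intermediate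
10 | diisopinocampheylborinate of alcohol 11 (not isolated) | C=C[C@H](C)[C@H](OB([C@@H]1C[C@@H]2C[C@H]([C@H]1C)C2(C)C)[C@@H]1C[C@@H]2C[C@H]([C@H]1C)C2(C)C)COC(=O)c1c(C)c(C)c(OCc2ccccc2)c(C)c1OCc1ccccc1 | intermediate
11 | (2S,3S)-2-hydroxy-3-methylpent-4-en-1-yl 2,4-bis(benzyloxy)-3,5,6-trimethylbenzoate | C=C[C@H](C)[C@H](O)COC(=O)c1c(C)c(C)c(OCc2ccccc2)c(C)c1OCc1ccccc1 | intermediate
12 | (2S,3S)-2-[(tert-butyldimethylsilyl)oxy]-3-methylpent-4-en-1-yl 2,4-bis(benzyloxy)-3,5,6-trimethylbenzoate | C=C[C@H](C)[C@H](O[Si](C)(C)C(C)(C)C)COC(=O)c1c(C)c(C)c(OCc2ccccc2)c(C)c1OCc1ccccc1 | intermediate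
13 | (2S,3S)-2-[(tert-butyldimethylsilyl)oxy]-4,5-dihydroxy-3-methylpentyl 2,4-bis(benzyloxy)-3,5,6-trimethylbenzoate (both C4 epimers, not isolated) | OCC(O)[C@H](C)[C@H](O[Si](C)(C)C(C)(C)C)COC(=O)c1c(C)c(C)c(OCc2ccccc2)c(C)c1OCc1ccccc1 | intermediate
14 | (2S,3R)-2-[(tert-butyldimethylsilyl)oxy]-3-methyl-4-oxobutyl 2,4-bis(benzyloxy)-3,5,6-trimethylbenzoate | O=C[C@H](C)[C@H](O[Si](C)(C)C(C)(C)C)COC(=O)c1c(C)c(C)c(OCc2ccccc2)c(C)c1OCc1ccccc1 | intermediate
15 | 3-(triphenylphosphoranylidene)butan-2-one | CC(=O)C(C)=P(c1ccccc1)(c1ccccc1)c1ccccc1 | starting material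
16 | (2S,3S,4E)-2-[(tert-butyldimethylsilyl)oxy]-3,5-dimethyl-6-oxohept-4-en-1-yl 2,4-bis(benzyloxy)-3,5,6-trimethylbenzoate | CC(=O)/C(C)=C/[C@H](C)[C@H](O[Si](C)(C)C(C)(C)C)COC(=O)c1c(C)c(C)c(OCc2ccccc2)c(C)c1OCc1ccccc1 | intermediate
17 | dibenzyl malonate | O=C(CC(=O)OCc1ccccc1)OCc1ccccc1 | starting material
18 | dibenzyl 2-[(5S,6S)-7-{[2,4-bis(benzyloxy)-3,5,6-trimethylbenzoyl]oxy}-6-[(tert-butyldimethylsilyl)oxy]-3,5-dimethyl-2-oxoheptan-4-yl]propanedioate (mixture at C3 and C4 of the heptane chain, not isolated) | CC(=O)C(C)C(C(C(=O)OCc1ccccc1)C(=O)OCc1ccccc1)[C@H](C)[C@H](O[Si](C)(C)C(C)(C)C)COC(=O)c1c(C)c(C)c(OCc2ccccc2)c(C)c1OCc1ccccc1 | intermediate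
19 | benzyl 2-[(2S,3S)-4-{[2,4-bis(benzyloxy)-3,5,6-trimethylbenzoyl]oxy}-3-[(tert-butyldimethylsilyl)oxy]butan-2-yl]-3-methyl-4,6-dioxocyclohexane-1-carboxylate (keto tautomer drawn, mixture at the three ring stereocentres) | O=C1CC(=O)C(C)C(C1C(=O)OCc1ccccc1)[C@H](C)[C@H](O[Si](C)(C)C(C)(C)C)COC(=O)c1c(C)c(C)c(OCc2ccccc2)c(C)c1OCc1ccccc1 | intermediate
20 | benzyl 2-[(2S,3S)-4-{[2,4-bis(benzyloxy)-3,5,6-trimethylbenzoyl]oxy}-3-[(tert-butyldimethylsilyl)oxy]butan-2-yl]-4,6-dihydroxy-3-methylbenzoate | Oc1cc(O)c(C(=O)OCc2ccccc2)c(c1C)[C@H](C)[C@H](O[Si](C)(C)C(C)(C)C)COC(=O)c1c(C)c(C)c(OCc2ccccc2)c(C)c1OCc1ccccc1 | intermediate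
21 | benzyl 2-[(2S,3S)-4-{[2,4-bis(benzyloxy)-3,5,6-trimethylbenzoyl]oxy}-3-[(tert-butyldimethylsilyl)oxy]butan-2-yl]-6-hydroxy-4-methoxy-3-methylbenzoate | COc1cc(O)c(C(=O)OCc2ccccc2)c(c1C)[C@H](C)[C@H](O[Si](C)(C)C(C)(C)C)COC(=O)c1c(C)c(C)c(OCc2ccccc2)c(C)c1OCc1ccccc1 | intermediate
22 | benzyl 2-[(2S,3S)-4-{[2,4-bis(benzyloxy)-3,5,6-trimethylbenzoyl]oxy}-3-hydroxybutan-2-yl]-6-hydroxy-4-methoxy-3-methylbenzoate | COc1cc(O)c(C(=O)OCc2ccccc2)c(c1C)[C@H](C)[C@H](O)COC(=O)c1c(C)c(C)c(OCc2ccccc2)c(C)c1OCc1ccccc1 | intermediate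
23 | benzyl 2-[(2S)-4-{[2,4-bis(benzyloxy)-3,5,6-trimethylbenzoyl]oxy}-3-oxobutan-2-yl]-6-hydroxy-4-methoxy-3-methylbenzoate | COc1cc(O)c(C(=O)OCc2ccccc2)c(c1C)[C@H](C)C(=O)COC(=O)c1c(C)c(C)c(OCc2ccccc2)c(C)c1OCc1ccccc1 | intermediate
24 | 2-[(2S)-4-[(2,4-dihydroxy-3,5,6-trimethylbenzoyl)oxy]-3-oxobutan-2-yl]-6-hydroxy-4-methoxy-3-methylbenzoic acid (not isolated) | COc1cc(O)c(C(=O)O)c(c1C)[C@H](C)C(=O)COC(=O)c1c(C)c(C)c(O)c(C)c1O | intermediate
25 | [(3R,4S)-3,8-dihydroxy-6-methoxy-4,5-dimethyl-1-oxo-3,4-dihydro-1H-isochromen-3-yl]methyl 2,4-dihydroxy-3,5,6-trimethylbenzoate | COc1cc(O)c2c(c1C)[C@H](C)[C@](O)(COC(=O)c1c(C)c(C)c(O)c(C)c1O)OC2=O | target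

**Count and risks**

Total step count: 16. Longest linear sequence: 16 steps (1 to 25); 15 and 17 are purchased.

Steps most likely to fail:

1. Step 11. Conjugate addition to the α-methyl, γ-branched enone may be slower than γ-deprotonation at C4, which would scramble C4, deconjugate the enone or expel the C3 silyloxy group; reversal of the Michael step before ring closure is the second danger. Fallback: setting out from aldehyde 14, so that enone 16 is bypassed, Knoevenagel condensation with 17 (TiCl4, pyridine, THF, 0 °C) should give the alkylidene malonate F1, a much stronger acceptor. Mukaiyama–Michael addition of (Z)-2-(trimethylsilyloxy)but-2-ene (TiCl4, CH2Cl2, −78 °C) then forms the C4a–C5 bond under non-basic conditions. After aqueous work-up this delivers keto diester 18, where the route is rejoined; 18 is closed to 19 by the NaH treatment of step 11.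

2. Step 12. The quinone may add the enol as a carbon or oxygen nucleophile instead of accepting hydride, or go on to oxidize the product phenol at the C5 methyl group. Fallback: from 19, electrophilic bromination (pyridinium tribromide, NaOAc, CH2Cl2, 0 °C) should give the bromodione F2. Dehydrobromination with LiBr and Li2CO3 in DMF at 80 °C, the classical passage from α-bromo ketones to enones, followed by tautomerization, returns to the route at 20.

3. Step 7. The α-acyloxy aldehyde may hydrate and self-condense before it meets the borane, and facial selectivity short of complete cannot be upgraded later, because C4 remains the only reagent-set stereocentre. Fallback: from acid 6, O-alkylation with 2-bromoethanol (K2CO3, DMF) gives the 2-hydroxyethyl ester F3. Iridium-catalysed transfer-hydrogenative anti-crotylation (Krische crotylation) then acts on the alcohol directly: [Ir(cod)Cl]2, the SEGPHOS enantiomer that leads to the (2S,3S) product, 4-cyano-3-nitrobenzoic acid, Cs2CO3, but-3-en-2-yl acetate, THF, 70 °C. The aldehyde exists only transiently at the metal, and the route is rejoined at 11.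

**Further compounds**

F1 | step 11 | dibenzyl 2-[(2S,3S)-4-{[2,4-bis(benzyloxy)-3,5,6-trimethylbenzoyl]oxy}-3-[(tert-butyldimethylsilyl)oxy]-2-methylbutylidene]propanedioate | O=C(OCc1ccccc1)C(=C[C@H](C)[C@H](O[Si](C)(C)C(C)(C)C)COC(=O)c1c(C)c(C)c(OCc2ccccc2)c(C)c1OCc1ccccc1)C(=O)OCc1ccccc1
F2 | step 12 | benzyl 5-bromo-2-[(2S,3S)-4-{[2,4-bis(benzyloxy)-3,5,6-trimethylbenzoyl]oxy}-3-[(tert-butyldimethylsilyl)oxy]butan-2-yl]-3-methyl-4,6-dioxocyclohexane-1-carboxylate | O=C1C(Br)C(=O)C(C)C(C1C(=O)OCc1ccccc1)[C@H](C)[C@H](O[Si](C)(C)C(C)(C)C)COC(=O)c1c(C)c(C)c(OCc2ccccc2)c(C)c1OCc1ccccc1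
F3 | step 7 | 2-hydroxyethyl 2,4-bis(benzyloxy)-3,5,6-trimethylbenzoate | OCCOC(=O)c1c(C)c(C)c(OCc2ccccc2)c(C)c1OCc1ccccc1
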